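**Retrosynthetic overview**
1. Numbering: ring C1 carries C7 (CH2OBz), C2 is the vinyl CH, C3 and C4 carry OH, C5 carries OBz, C6 carries OH. The target is 3R,4S,5R,6S, with O3 and O6 on one face and O4 and O5 on the other.
2. Feature: C7–C1(=C2)–C6(OH) is an α-(hydroxyalkyl)enal (Baylis–Hillman) unit once C7 is at the aldehyde level. C2–C6, with O3/O4 trans and O4/O5 cis, are C1–C5 of D-arabinose.
3. Endgame: the O5 benzoate comes from opening an O4/O5 cis-orthobenzoate to the axial ester. The O7 benzoate comes from acylating the C7 alcohol made by 1,2-reduction of the enal.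
4. The only carbocycle (C1–C6) is closed once, through the C1–C6 bond, by an intramolecular Morita–Baylis–Hillman reaction of an (E)-hept-2-enedial (O3 silyl, O4/O5 acetonide).
5. The dialdehyde comes from 2-O-TBS-3,4-O-isopropylidene-D-arabinopyranose by Wittig extension with an ester ylide (brings C1 and C7), DIBAL-H reduction and double oxidation.

Key step: step 8

Assumption: in 16 and 18 the half-chair is taken to keep C6–OSi pseudo-axial (A(1,2) strain against C7), so that C5–O is axial and C4–O equatorial; step 13 rests on this. From 11 onward the spatial arrangement at C3–C6 is unchanged, and the CIP letters change only with substituent priorities.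

Step 1
Reactants: 1 D-arabinose; 2 benzyl alcohol
Product: 3 benzyl β-D-arabinopyranoside
Conditions: BnOH (solvent), anhydrous HCl (cat.), 50 °C then rt; crystallisation
Reagents that add atoms: benzyl alcohol, OCc1ccccc1
Why: Fischer glycosidation under thermodynamic control should give the crystalline pyranoside with the anomeric benzyloxy group axial (β-D); no carbinol stereocentre is touched.

Step 2
Reactants: 3 benzyl β-D-arabinopyranoside
Product: 4 benzyl 3,4-O-isopropylidene-β-D-arabinopyranoside
Conditions: Me2C(OMe)2, p-TsOH·H2O (cat.), acetone, rt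
Reagents that add atoms: 2,2-dimethoxypropane, COC(C)(C)OC
Why: Acid-catalysed transacetalisation; only the cis O3/O4 pair of the pyranoside (O4/O5 of the future ring) can close an unstrained dioxolane, so O2 stays free.

Step 3
Reactants: 4 benzyl 3,4-O-isopropylidene-β-D-arabinopyranoside
Product: 5 benzyl 2-O-(tert-butyldimethylsilyl)-3,4-O-isopropylidene-β-D-arabinopyranoside
Conditions: TBSCl, imidazole, DMF, 40 °C
Reagents that add atoms: tert-butyldimethylsilyl chloride, CC(C)(C)[Si](C)(C)Cl
Why: Imidazole-promoted silylation of the single free (equatorial) hydroxyl; this oxygen becomes O3 of the ring.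

Step 4
Reactants: 5 benzyl 2-O-(tert-butyldimethylsilyl)-3,4-O-isopropylidene-β-D-arabinopyranoside
Product: 6 2-O-(tert-butyldimethylsilyl)-3,4-O-isopropylidene-D-arabinopyranose (anomeric mixture)
Conditions: H2 (1 atm), 10% Pd/C, EtOAc, rt
Reagents that add atoms: none
Why: Hydrogenolysis of the benzyl glycoside frees the lactol; in EtOAc (not MeOH) the silyl ether and the acetonide should be inert.

Step 5
Reactants: 6 2-O-(tert-butyldimethylsilyl)-3,4-O-isopropylidene-D-arabinopyranose; 7 ethyl (triphenylphosphoranylidene)acetate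
Product: 8 ethyl (2E,4R,5R,6R)-4-[(tert-butyldimethylsilyl)oxy]-7-hydroxy-5,6-(isopropylidenedioxy)hept-2-enoate (chain C1–C7 = ring C7, C1–C6)
Conditions: Ph3P=CHCO2Et, toluene, 80 °C
Reagents that add atoms: ethyl (triphenylphosphoranylidene)acetate, CCOC(=O)C=P(c1ccccc1)(c1ccccc1)c1ccccc1
Why: Wittig olefination of the open-chain aldehyde in equilibrium with the lactol, E-selective with the stabilised ylide; the ester ylide is used because the enoate cannot be olefinated again and, without base, its liberated primary hydroxyl should not add back to C2 (oxa-Michael) as it would to an enal.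

Step 6
Reactants: 8 ethyl (2E,4R,5R,6R)-4-[(tert-butyldimethylsilyl)oxy]-7-hydroxy-5,6-(isopropylidenedioxy)hept-2-enoate
Product: 9 (2E,4R,5R,6R)-4-[(tert-butyldimethylsilyl)oxy]-5,6-(isopropylidenedioxy)hept-2-ene-1,7-diol
Conditions: i-Bu2AlH (3.5 equiv), CH2Cl2, −78 °C; aq. potassium sodium tartrate
Reagents that add atoms: none
Why: DIBAL-H reduces the conjugated ester 1,2 to the allylic alcohol with the alkene geometry kept; silyl ether and acetonide are inert.

Step 7
Reactants: 9 (2E,4R,5R,6R)-4-[(tert-butyldimethylsilyl)oxy]-5,6-(isopropylidenedioxy)hept-2-ene-1,7-diol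
Product: 10 (2E,4R,5R,6S)-4-[(tert-butyldimethylsilyl)oxy]-5,6-(isopropylidenedioxy)hept-2-enedial
Conditions: Dess–Martin periodinane (2.6 equiv), pyridine, CH2Cl2, 0 °C to rt; used crude
Reagents that add atoms: none
Why: Dess–Martin oxidation takes both primary alcohols to aldehydes under near-neutral, amine-poor conditions, so the hydroxy-enal stage is short-lived and the α-alkoxy aldehyde centre should not epimerise.

Step 8
Reactants: 10 (2E,4R,5R,6S)-4-[(tert-butyldimethylsilyl)oxy]-5,6-(isopropylidenedioxy)hept-2-enedial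
Product: 11 (3R,4R,5R,6S)-3-[(tert-butyldimethylsilyl)oxy]-6-hydroxy-4,5-(isopropylidenedioxy)cyclohex-1-ene-1-carbaldehyde
Conditions: PMe3 (0.3 equiv, 1 M in THF), t-AmOH, degassed, 0 °C to rt
Reagents that add atoms: none
Why: Intramolecular Morita–Baylis–Hillman reaction: PMe3 adds to C2 of the enal and erases the alkene geometry, the β-phosphonium enolate attacks the C6 aldehyde through C1, and proton transfer from C1 with loss of PMe3 restores C1=C2 with C7 still an aldehyde. The closest known reaction type is the phosphine- or amine-catalysed cyclisation of hept-2-enedial and of ω-formyl enoates and enones to 6-hydroxycyclohex-1-ene carbonyl compounds. The one ring closes in the 6-(enolexo)-exo-trig mode. The new C6 carbinol is set by a chair-like transition state with C3–OSi and C4–O equatorial, C5–O held axial by the cis-dioxolane, and the aldehyde oxygen axial and antiperiplanar to C5–O (dipole-opposed), which gives C6–O trans to C5–O; the aldol step is reversible, and the trans isomer with C6–O pseudo-axial (no A(1,2) strain against the formyl group) is also the expected thermodynamic product. The step needs this facial selectivity and retention of C5, which is α to the C6 aldehyde and epimerisable; the cis-fused dioxolane pre-folds C3–C6 so that closure should outrun enolisation, and a weakly basic phosphine in a tertiary alcohol keeps free alkoxide low. The enal is the only Michael acceptor, so no cross-reaction competes.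

Step 9
Reactants: 11 (3R,4R,5R,6S)-3-[(tert-butyldimethylsilyl)oxy]-6-hydroxy-4,5-(isopropylidenedioxy)cyclohex-1-ene-1-carbaldehyde
Product: 12 (3R,4R,5S,6S)-3,6-bis[(tert-butyldimethylsilyl)oxy]-4,5-(isopropylidenedioxy)cyclohex-1-ene-1-carbaldehyde
Conditions: TBSOTf, 2,6-lutidine, CH2Cl2, −78 to 0 °C
Reagents that add atoms: tert-butyldimethylsilyl trifluoromethanesulfonate, CC(C)(C)[Si](C)(C)OS(=O)(=O)C(F)(F)F
Why: Silyl triflate silylation of the hindered secondary allylic alcohol caps the aldol hydroxyl, which blocks retro-aldol opening and removes any selectivity question in the later benzoylation.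

Step 10
Reactants: 12 (3R,4R,5S,6S)-3,6-bis[(tert-butyldimethylsilyl)oxy]-4,5-(isopropylidenedioxy)cyclohex-1-ene-1-carbaldehyde
Product: 13 [(3R,4R,5S,6S)-3,6-bis[(tert-butyldimethylsilyl)oxy]-4,5-(isopropylidenedioxy)cyclohex-1-en-1-yl]methanol
Conditions: NaBH4, CeCl3·7H2O, MeOH, −40 °C
Reagents that add atoms: none
Why: Luche reduction gives clean 1,2-reduction of the enal to the primary allylic alcohol (C7) and creates no stereocentre.

Step 11
Reactants: 13 [(3R,4R,5S,6S)-3,6-bis[(tert-butyldimethylsilyl)oxy]-4,5-(isopropylidenedioxy)cyclohex-1-en-1-yl]methanol; 14 benzoyl chloride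
Product: 15 [(3R,4R,5S,6S)-3,6-bis[(tert-butyldimethylsilyl)oxy]-4,5-(isopropylidenedioxy)cyclohex-1-en-1-yl]methyl benzoate
Conditions: BzCl, pyridine, DMAP (cat.), CH2Cl2, 0 °C
Reagents that add atoms: benzoyl chloride, O=C(Cl)c1ccccc1
Why: DMAP-catalysed acylation of the only free hydroxyl installs the O7 benzoate.

Step 12
Reactants: 15 [(3R,4R,5S,6S)-3,6-bis[(tert-butyldimethylsilyl)oxy]-4,5-(isopropylidenedioxy)cyclohex-1-en-1-yl]methyl benzoate
Product: 16 [(3R,4R,5S,6S)-3,6-bis[(tert-butyldimethylsilyl)oxy]-4,5-dihydroxycyclohex-1-en-1-yl]methyl benzoate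
Conditions: TFA/H2O (9:1), CH2Cl2, 0 °C; aq. NaHCO3 quench at full conversion
Reagents that add atoms: none
Why: Acid-catalysed acetal hydrolysis; at 0 °C the isopropylidene acetal should cleave well before the two hindered secondary silyl ethers or the benzoate.

Step 13
Reactants: 16 [(3R,4R,5S,6S)-3,6-bis[(tert-butyldimethylsilyl)oxy]-4,5-dihydroxycyclohex-1-en-1-yl]methyl benzoate; 17 trimethyl orthobenzoate
Product: 19 [(3R,4R,5S,6S)-5-(benzoyloxy)-3,6-bis[(tert-butyldimethylsilyl)oxy]-4-hydroxycyclohex-1-en-1-yl]methyl benzoate, via 4,5-O-(α-methoxybenzylidene) orthoester 18 (not isolated)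
Conditions: PhC(OMe)3, CSA (cat.), MeCN, rt; then AcOH/H2O (4:1), 0 °C to rt
Reagents that add atoms: trimethyl orthobenzoate, COC(OC)(OC)c1ccccc1; water, O
Why: Acid-catalysed orthoester exchange closes the cyclic orthobenzoate on the only cis-diol, and hydrolytic opening of the derived 2-hydroxy-1,3-dioxolane follows the axial-ester rule for cis-fused orthoesters, so axial O5 should keep the benzoyl group and equatorial O4 be released.

Step 14
Reactants: 19 [(3R,4R,5S,6S)-5-(benzoyloxy)-3,6-bis[(tert-butyldimethylsilyl)oxy]-4-hydroxycyclohex-1-en-1-yl]methyl benzoate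
Product: 20 [(3R,4S,5R,6S)-5-(benzoyloxy)-3,4,6-trihydroxycyclohex-1-en-1-yl]methyl benzoate (CNP0198957.1)
Conditions: HF·pyridine, pyridine, THF, 0 °C to rt
Reagents that add atoms: none
Why: Fluoride desilylation in a weakly acidic buffered medium should remove both secondary TBS ethers without the alkoxide intermediates that would let the C5 benzoate migrate to O4 or O6.

**Compound list**
1 | D-arabinose | O=C[C@@H](O)[C@H](O)[C@H](O)CO | starting material
2 | benzyl alcohol | OCc1ccccc1 | starting material
3 | benzyl β-D-arabinopyranoside | c1ccccc1CO[C@H]1[C@@H](O)[C@H](O)[C@H](O)CO1 | intermediate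
4 | benzyl 3,4-O-isopropylidene-β-D-arabinopyranoside | c1ccccc1CO[C@H]1[C@@H](O)[C@H](O2)[C@H](OC2(C)C)CO1 | intermediate
5 | benzyl 2-O-(tert-butyldimethylsilyl)-3,4-O-isopropylidene-β-D-arabinopyranoside | c1ccccc1CO[C@H]1[C@@H](O[Si](C)(C)C(C)(C)C)[C@H](O2)[C@H](OC2(C)C)CO1 | intermediate
6 | 2-O-(tert-butyldimethylsilyl)-3,4-O-isopropylidene-D-arabinopyranose (anomeric mixture) | OC1[C@@H](O[Si](C)(C)C(C)(C)C)[C@H](O2)[C@H](OC2(C)C)CO1 | intermediate
7 | ethyl (triphenylphosphoranylidene)acetate | CCOC(=O)C=P(c1ccccc1)(c1ccccc1)c1ccccc1 | starting material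
8 | ethyl (2E,4R,5R,6R)-4-[(tert-butyldimethylsilyl)oxy]-7-hydroxy-5,6-(isopropylidenedioxy)hept-2-enoate | CCOC(=O)/C=C/[C@@H](O[Si](C)(C)C(C)(C)C)[C@H](O1)[C@H](OC1(C)C)CO | intermediate
9 | (2E,4R,5R,6R)-4-[(tert-butyldimethylsilyl)oxy]-5,6-(isopropylidenedioxy)hept-2-ene-1,7-diol | OC/C=C/[C@@H](O[Si](C)(C)C(C)(C)C)[C@H](O1)[C@H](OC1(C)C)CO | intermediate
10 | (2E,4R,5R,6S)-4-[(tert-butyldimethylsilyl)oxy]-5,6-(isopropylidenedioxy)hept-2-enedial | O=C/C=C/[C@@H](O[Si](C)(C)C(C)(C)C)[C@H](O1)[C@H](OC1(C)C)C=O | intermediate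
11 | (3R,4R,5R,6S)-3-[(tert-butyldimethylsilyl)oxy]-6-hydroxy-4,5-(isopropylidenedioxy)cyclohex-1-ene-1-carbaldehyde | O=CC1=C[C@@H](O[Si](C)(C)C(C)(C)C)[C@H](O2)[C@H](OC2(C)C)[C@H]1O | intermediate
12 | (3R,4R,5S,6S)-3,6-bis[(tert-butyldimethylsilyl)oxy]-4,5-(isopropylidenedioxy)cyclohex-1-ene-1-carbaldehyde | O=CC1=C[C@@H](O[Si](C)(C)C(C)(C)C)[C@H](O2)[C@H](OC2(C)C)[C@H]1O[Si](C)(C)C(C)(C)C | intermediate
13 | [(3R,4R,5S,6S)-3,6-bis[(tert-butyldimethylsilyl)oxy]-4,5-(isopropylidenedioxy)cyclohex-1-en-1-yl]methanol | OCC1=C[C@@H](O[Si](C)(C)C(C)(C)C)[C@H](O2)[C@H](OC2(C)C)[C@H]1O[Si](C)(C)C(C)(C)C | intermediate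
14 | benzoyl chloride | O=C(Cl)c1ccccc1 | starting material
15 | [(3R,4R,5S,6S)-3,6-bis[(tert-butyldimethylsilyl)oxy]-4,5-(isopropylidenedioxy)cyclohex-1-en-1-yl]methyl benzoate | O=C(OCC1=C[C@@H](O[Si](C)(C)C(C)(C)C)[C@H](O2)[C@H](OC2(C)C)[C@H]1O[Si](C)(C)C(C)(C)C)c1ccccc1 | intermediate
16 | [(3R,4R,5S,6S)-3,6-bis[(tert-butyldimethylsilyl)oxy]-4,5-dihydroxycyclohex-1-en-1-yl]methyl benzoate | O=C(OCC1=C[C@@H](O[Si](C)(C)C(C)(C)C)[C@H](O)[C@H](O)[C@H]1O[Si](C)(C)C(C)(C)C)c1ccccc1 | intermediate
17 | trimethyl orthobenzoate | COC(OC)(OC)c1ccccc1 | starting material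
18 | 4,5-O-(α-methoxybenzylidene) orthoester of 16 (mixture at the orthoester carbon) | O=C(OCC1=C[C@@H](O[Si](C)(C)C(C)(C)C)[C@H](O2)[C@H](OC2(OC)c3ccccc3)[C@H]1O[Si](C)(C)C(C)(C)C)c1ccccc1 | intermediate
19 | [(3R,4R,5S,6S)-5-(benzoyloxy)-3,6-bis[(tert-butyldimethylsilyl)oxy]-4-hydroxycyclohex-1-en-1-yl]methyl benzoate | O=C(OCC1=C[C@@H](O[Si](C)(C)C(C)(C)C)[C@H](O)[C@H](OC(=O)c2ccccc2)[C@H]1O[Si](C)(C)C(C)(C)C)c1ccccc1 | intermediate
20 | [(3R,4S,5R,6S)-5-(benzoyloxy)-3,4,6-trihydroxycyclohex-1-en-1-yl]methyl benzoate | O=C(OCC1=C[C@@H](O)[C@H](O)[C@H](OC(=O)c2ccccc2)[C@H]1O)c1ccccc1 | target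

Total step count: 14. Longest linear sequence: 14 steps, from D-arabinose.

**Steps most likely to fail**

Step 8 (key step). The phosphine may add too slowly to C2, which is flanked by the silyloxy-bearing C3; C5 may epimerise through enolisation of the C6 aldehyde; or the aldehyde face may be attacked with poor selectivity. The fallback sets out from 10 and comes back at 11. It replaces the catalytic, reversible zwitterionic closure by a stoichiometric thiolate-triggered Michael–aldol sequence under kinetic control. PhSH with catalytic PhSLi in THF at −78 to −40 °C should add sulfur to C2, and the lithium enolate should close onto the C6 aldehyde to give the 2-phenylthio aldol F1 (a C1/C2 mixture, which does not matter). Oxidation at sulfur with mCPBA at −78 °C should give the sulfoxide F2. Warming F2 with Et3N should eliminate benzenesulfenic acid across C1–C2 towards the acidic C1–H and deliver 11.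

Step 13. The hemi-orthoester may open towards the O4 ester if the ring reacts through the other half-chair (C5–O equatorial), or the benzoyl group may drift between O5 and O4 under the acidic opening. The fallback sets out from 16 and comes back at 19. It uses tin-acetal acylation, which delivers the acyl group to the equatorial oxygen of a cis-diol, that is, to the oxygen that orthoester opening leaves free. Bu2SnO in toluene at reflux with water removal should give the 4,5-O-dibutylstannylene acetal F3, and BzCl (1.05 equiv) at 0 °C should then give 19.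

Step 12. Partial loss of one or both silyl ethers may accompany hydrolysis of the acetonide. The fallback sets out from 15 and comes back at the target 20, so the silyl groups no longer need to survive. TFA/H2O (4:1) at rt should strip the acetonide and both TBS groups to give the 7-O-benzoyl tetraol F4. PhC(OMe)3 (1.1 equiv) with catalytic CSA in MeCN should close the orthobenzoate F5 on the only cis-diol (O4/O5), the trans-disposed free hydroxyls being tolerated. AcOH/H2O (4:1) should open it to the axial C5 benzoate 20 directly, with steps 13 and 14 omitted.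

**Further compounds**
F1 | step 8 | (3S,4R,5R,6S)-3-[(tert-butyldimethylsilyl)oxy]-6-hydroxy-4,5-(isopropylidenedioxy)-2-(phenylthio)cyclohexane-1-carbaldehyde (C1/C2 mixture) | O=CC1C(Sc2ccccc2)[C@@H](O[Si](C)(C)C(C)(C)C)[C@H](O2)[C@H](OC2(C)C)[C@H]1O
F2 | step 8 | sulfoxide of F1, 2-(phenylsulfinyl) analogue (mixture at C1, C2 and S) | O=CC1C(S(=O)c2ccccc2)[C@@H](O[Si](C)(C)C(C)(C)C)[C@H](O2)[C@H](OC2(C)C)[C@H]1O
F3 | step 13 | 4,5-O-dibutylstannylene acetal of 16 | O=C(OCC1=C[C@@H](O[Si](C)(C)C(C)(C)C)[C@H](O2)[C@H](O[Sn]2(CCCC)CCCC)[C@H]1O[Si](C)(C)C(C)(C)C)c1ccccc1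
F4 | step 12 | [(3R,4S,5R,6S)-3,4,5,6-tetrahydroxycyclohex-1-en-1-yl]methyl benzoate | O=C(OCC1=C[C@@H](O)[C@H](O)[C@H](O)[C@H]1O)c1ccccc1
F5 | step 12 | 4,5-O-(α-methoxybenzylidene) orthoester of F4 (mixture at the orthoester carbon) | O=C(OCC1=C[C@@H](O)[C@H](O2)[C@H](OC2(OC)c3ccccc3)[C@H]1O)c1ccccc1
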